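The tetramer is cut at the U2 C4–U3 C8 bond into a bromine-capped epigallocatechin dimer and a galloylated U3–U4 dimer. Everything rests on building ring C of U3 from a 4H-chromene: one copper/palladium arylboration across its C2=C3 enol ether joins ring B to C2 and boron to C3, syn and on the α face, away from the 4β aryl group (C8 of U4) at C4. This gives the 2,3-cis-3,4-trans pattern with boron as a masked, unique C3 hydroxyl for the gallate. The precursor is the perbenzylated 4β-(epicatechin-8-yl)-5,7-bis(benzyloxy)-4H-chromene, whose C4 is set by a chiral-acid-controlled o-quinone methide cycloaddition.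

Key step: step 10

Conventions: Bn = benzyl; U1–U4 are the flavan units from the top; α/β refer to the usual flavan drawing (ring A left, O1 up), α being the face of ring B and O3 in U3.
Assumption: in step 6 the (R)-configured acid is taken as matched to the 4β epimer; if induction runs the other way its enantiomer is used, and the two C4 epimers are diastereomers and separable in any case.
Design remark: every hydroxyl of chromene 15, O3 of U4 included, is a benzyl ether, so no acidic OH meets NaOtBu and the hydroxyl later made at C3 of U3 is the only free one; the 5-benzyloxy group peri to C4 holds the C4 aryl group pseudoaxial.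

Step 1
Reactants: 1 (−)-epicatechin; 2 benzyl bromide
Product: 3 5,7,3',4'-tetra-O-benzyl-(−)-epicatechin
Conditions: BnBr (4.4 equiv), K2CO3, DMF, 0 °C to rt, N2
Reagents that add atoms: benzyl bromide, BrCc1ccccc1
Why: Williamson ether synthesis in which carbonate deprotonates only the four phenols, so the secondary C3 hydroxyl stays free and C2 and C3 are untouched.

Step 2
Reactants: 3 5,7,3',4'-tetra-O-benzyl-(−)-epicatechin; 4 N-bromosuccinimide
Product: 5 8-bromo-5,7,3',4'-tetra-O-benzyl-(−)-epicatechin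
Conditions: NBS (1.0 equiv), CH2Cl2, −78 °C to 0 °C
Reagents that add atoms: N-bromosuccinimide, O=C1CCC(=O)N1Br
Why: Electrophilic aromatic bromination should go to C8 of ring A, the most nucleophilic and least hindered position of a 5,7-dialkoxychroman, and leave the less activated ring B alone.

Step 3
Reactants: 5 8-bromo-5,7,3',4'-tetra-O-benzyl-(−)-epicatechin; 2 benzyl bromide
Product: 6 8-bromo-3,5,7,3',4'-penta-O-benzyl-(−)-epicatechin
Conditions: NaH, BnBr, Bu4NI (cat.), THF/DMF, 0 °C to rt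
Reagents that add atoms: benzyl bromide, BrCc1ccccc1
Why: Williamson ether synthesis on the secondary alkoxide, safe for C2 because no phenol is free to open ring C, which masks O3 of U4 against the later acylation.

Step 4
Reactants: 7 2,4,6-trihydroxybenzaldehyde; 2 benzyl bromide
Product: 8 4,6-bis(benzyloxy)-2-hydroxybenzaldehyde
Conditions: BnBr (2.05 equiv), K2CO3 (2.1 equiv), DMF, 0 °C to rt
Reagents that add atoms: benzyl bromide, BrCc1ccccc1
Why: Williamson ether synthesis that should stop at the diether because the remaining hydroxyl is hydrogen-bonded to the formyl group and is the least acidic and least nucleophilic.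

Step 5
Reactants: 6 8-bromo-3,5,7,3',4'-penta-O-benzyl-(−)-epicatechin; 8 4,6-bis(benzyloxy)-2-hydroxybenzaldehyde
Product: 11 [4,6-bis(benzyloxy)-2-hydroxyphenyl](3,5,7,3',4'-penta-O-benzyl-epicatechin-8-yl)methanol (both carbinol epimers), via 8-lithio-penta-O-benzyl-epicatechin 9 (not isolated), via sodium 3,5-bis(benzyloxy)-2-formylphenoxide 10 (not isolated)
Conditions: 8, NaH, THF, 0 °C; 6, n-BuLi, THF, −78 °C; phenoxide solution added to the aryllithium, −78 to −20 °C; H2O, pH 7 buffer; used crude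
Reagents that add atoms: none
Why: Bromine–lithium exchange at C8 followed by 1,2-addition of the aryllithium to the aldehyde, whose phenol is held as the sodium phenoxide so that it cannot protonate the carbanion; the carbinol centre forms without control, which is harmless because it becomes planar in step 6.

Step 6
Reactants: 11 salicyl carbinol; 12 ethyl vinyl ether
Product: 14 5,7-bis(benzyloxy)-2-ethoxy-4β-(penta-O-benzyl-epicatechin-8-yl)chroman (C2 anomers admissible), via o-quinone methide 13 (not isolated)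
Conditions: (R)-TRIP [(R)-3,3'-bis(2,4,6-triisopropylphenyl)-1,1'-binaphthyl-2,2'-diyl hydrogen phosphate] (10 mol %), ethyl vinyl ether (5 equiv), 4 Å MS, toluene, −40 to 0 °C
Reagents that add atoms: ethyl vinyl ether, C=COCC
Why: The phosphoric acid ionises either carbinol epimer to the hydrogen-bonded o-quinone methide, and ethyl vinyl ether adds in an inverse-electron-demand oxa-Diels–Alder reaction (the acid-catalysed o-quinone methide [4+2] with electron-rich alkenes) in which the chiral phosphate pocket chooses the face of the methide carbon and so sets C4 as 4β, while the acetal centre C2 is removed in step 7.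

Step 7
Reactants: 14 2-ethoxychroman
Product: 15 5,7-bis(benzyloxy)-4β-(3,5,7,3',4'-penta-O-benzyl-epicatechin-8-yl)-4H-chromene
Conditions: TMSOTf (1.3 equiv), i-Pr2NEt (2 equiv), CH2Cl2, −30 °C to rt; Et3N-deactivated silica
Reagents that add atoms: none
Why: TMSOTf activates the exocyclic ethoxy group and the amine removes H3 from the aryl-oxocarbenium ion at C2 (acetal-to-enol-ether elimination), so both anomers give the same C2=C3 enol ether and C4 is not involved.

Step 8
Reactants: 16 5-bromo-1,2,3-trimethoxybenzene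
Product: 17 5-bromobenzene-1,2,3-triol
Conditions: BBr3 (3.6 equiv), CH2Cl2, −78 °C to rt; then H2O
Reagents that add atoms: none
Why: Lewis-acid cleavage of the three aryl methyl ethers (BBr3 demethylation), to which the aryl bromide is inert.

Step 9
Reactants: 17 5-bromobenzene-1,2,3-triol; 2 benzyl bromide
Product: 18 5-bromo-1,2,3-tris(benzyloxy)benzene
Conditions: BnBr (3.3 equiv), K2CO3, DMF, rt, N2
Reagents that add atoms: benzyl bromide, BrCc1ccccc1
Why: Williamson ether synthesis on the three phenols under an inert atmosphere to protect the air-sensitive triol.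

Step 10
Reactants: 15 4β-aryl-4H-chromene; 18 5-bromo-1,2,3-tris(benzyloxy)benzene; 19 bis(pinacolato)diboron
Product: 21 benzylated U3–U4 dimer with a pinacolboronate at C3 of U3 (2α-aryl, 3α-boryl, 4β-aryl), via C2 alkylcopper adduct 20 (not isolated)
Conditions: (SIMes)CuCl (10 mol %; SIMes = 1,3-dimesityl-4,5-dihydroimidazol-2-ylidene), Pd(OAc)2 (5 mol %), RuPhos (10 mol %), 18 (1.5 equiv), B2pin2 (1.5 equiv), NaOtBu (1.5 equiv), toluene/THF, rt
Reagents that add atoms: 5-bromo-1,2,3-tris(benzyloxy)benzene, Brc1cc(OCc9ccccc9)c(OCc9ccccc9)c(OCc9ccccc9)c1; bis(pinacolato)diboron, CC1(C)OB(OC1(C)C)B1OC(C)(C)C(C)(C)O1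
Why: Proposed new method: (SIMes)Cu–Bpin, formed from the copper tert-butoxide and B2pin2, should add syn across C2=C3 with boron to C3 and monovalent copper to the oxygen-bearing C2; this alkylcopper transmetalates with retention to the arylpalladium bromide (divalent palladium) formed by oxidative addition of 18 to zerovalent palladium, and reductive elimination forms C2–C1'. The closest known reaction type is the cooperative copper/palladium syn-arylboration of styrenes and cyclic alkenes, and α-alkoxyalkyl metal species are known to pass to arylpalladium with retention. No ring is closed; the step makes the C3–B and C2–C1' bonds. Both new stereocentres come from one syn addition: C3 (boron α) is controlled by the 4β aryl group at C4, which the peri 5-benzyloxy group holds pseudoaxial so that it screens the β face, and C2 (ring B α) follows from syn delivery and retention. The step needs boron at C3, secured by the ring oxygen O1 because copper prefers the α-oxygenated, less hindered C2 over a position next to the crowded C4, and it needs β-hydride loss to be suppressed, secured by the ring because H3 ends up anti to the metal at C2.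

Step 11
Reactants: 21 C3 pinacolboronate; 22 sodium perborate
Product: 23 benzylated U3–U4 dimer with free 3-OH on U3 (2α-aryl, 3α-OH, 4β-aryl)
Conditions: NaBO3·4H2O (5 equiv), THF/H2O (1:1), rt
Reagents that add atoms: sodium perborate, [Na+].[Na+].O[B-]1(O)OO[B-](O)(O)OO1
Why: Peroxide attack on boron and 1,2-migration of C3 from boron to oxygen (boronate oxidation) proceed with retention, so the hydroxyl appears on the α face, cis to ring B.

Step 12
Reactants: 23 U3–U4 alcohol; 24 3,4,5-tris(benzyloxy)benzoic acid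
Product: 25 benzylated U3–U4 dimer 3-O-[3,4,5-tris(benzyloxy)benzoate] on U3
Conditions: 24 (2 equiv), DCC (2.5 equiv), DMAP (1 equiv), CH2Cl2, 0 °C to rt
Reagents that add atoms: 3,4,5-tris(benzyloxy)benzoic acid, OC(=O)c1cc(OCc9ccccc9)c(OCc9ccccc9)c(OCc9ccccc9)c1
Why: Steglich esterification of the only free hydroxyl in the molecule, with no change at C3.

Step 13
Reactants: 26 (−)-epigallocatechin; 2 benzyl bromide
Product: 27 5,7,3',4',5'-penta-O-benzyl-(−)-epigallocatechin
Conditions: BnBr (5.5 equiv), K2CO3, degassed DMF, 0 °C to rt, N2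
Reagents that add atoms: benzyl bromide, BrCc1ccccc1
Why: Williamson ether synthesis on the five phenols only, the C3 hydroxyl staying free under carbonate.

Step 14
Reactants: 27 penta-O-benzyl-epigallocatechin; 4 N-bromosuccinimide
Product: 28 8-bromo-5,7,3',4',5'-penta-O-benzyl-(−)-epigallocatechin
Conditions: NBS (1.0 equiv), CH2Cl2, −78 °C to 0 °C
Reagents that add atoms: N-bromosuccinimide, O=C1CCC(=O)N1Br
Why: Electrophilic bromination at C8 of ring A, the most nucleophilic position, which caps the future top unit against self-condensation.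

Step 15
Reactants: 28 8-bromo-penta-O-benzyl-epigallocatechin; 29 2-ethoxyethanol
Product: 30 8-bromo-4β-(2-ethoxyethoxy)-5,7,3',4',5'-penta-O-benzyl-epigallocatechin
Conditions: DDQ (2 equiv), 2-ethoxyethanol (5 equiv), CH2Cl2, rt
Reagents that add atoms: 2-ethoxyethanol, CCOCCO
Why: DDQ abstracts hydride from the benzylic C4 of the alkoxy-activated ring A (benzylic oxidation) and the alcohol traps the cation anti to O3 and ring B, giving the 4β ether.

Step 16
Reactants: 30 bromine-capped C4 ether; 27 penta-O-benzyl-epigallocatechin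
Product: 31 8-bromo-penta-O-benzyl-epigallocatechin-(4β→8)-penta-O-benzyl-epigallocatechin (U1–U2, both 3-OH free)
Conditions: 27 (1.5 equiv), TMSOTf (0.2 equiv), CH2Cl2, −78 °C; aq NaHCO3
Reagents that add atoms: none
Why: TMSOTf ionises the 2-ethoxyethoxy group to the ring A-stabilised C4 cation, which C8 of 27 captures in a Friedel–Crafts-type flavan condensation anti to O3 and ring B of the 2,3-cis unit to set the 4β (3,4-trans) bond, while the C8 bromine keeps 30 from reacting as a nucleophile.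

Step 17
Reactants: 31 U1–U2 dimer; 29 2-ethoxyethanol
Product: 32 U1–U2 dimer with a 4β-(2-ethoxyethoxy) group on U2
Conditions: DDQ (2 equiv), 2-ethoxyethanol (5 equiv), CH2Cl2, rt
Reagents that add atoms: 2-ethoxyethanol, CCOCCO
Why: Benzylic oxidation with DDQ at the only benzylic methylene on an activated ring A (C4 of U2), the diaryl methine hydrogen at C4 of U1 being shielded by its two ortho-disubstituted rings, with trapping by the alcohol trans to O3.

Step 18
Reactants: 32 C4-activated U1–U2 dimer; 25 galloylated U3–U4 dimer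
Product: 33 fully benzylated, 8-bromo-capped tetramer U1–U2–U3(gallate)–U4
Conditions: 32 (1.3 equiv), TMSOTf (0.2 equiv), CH2Cl2, −78 to −40 °C; aq NaHCO3
Reagents that add atoms: none
Why: TMSOTf ionises the 2-ethoxyethoxy group of 32 to the C4 cation of U2, which is captured in a Friedel–Crafts-type flavan condensation by C8 of U3 in 25, the most nucleophilic free position (flanked by O1, whereas both C6 positions lie between two benzyloxy groups), on the face anti to O3 and ring B of U2 to give the 4β bond, the bromine on U1 preventing self-condensation of 32.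

Step 19
Reactants: 33 protected tetramer
Product: 34 target tetramer (CNP0305998.1)
Conditions: H2 (1 atm), Pd(OH)2/C, Et3N (1.2 equiv), THF/MeOH/H2O, rt; Sephadex LH-20
Reagents that add atoms: none
Why: Hydrogenolysis over Pd(OH)2/C cleaves all twenty-three benzyl ethers and, buffered by Et3N, the C8–Br cap, while the gallate ester, the interflavan bonds and the eleven stereocentres are inert to hydrogen.

Compound list
1 | (−)-epicatechin (2R,3R) | Oc1cc(O)c2c(c1)O[C@H](c1ccc(O)c(O)c1)[C@H](O)C2 | starting material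
2 | benzyl bromide | BrCc1ccccc1 | starting material
3 | 5,7,3',4'-tetra-O-benzyl-(−)-epicatechin | c1c(OCc9ccccc9)cc(OCc9ccccc9)c2c1O[C@H](c8ccc(OCc9ccccc9)c(OCc9ccccc9)c8)[C@H](O)C2 | intermediate
4 | N-bromosuccinimide | O=C1CCC(=O)N1Br | starting material
5 | 8-bromo-5,7,3',4'-tetra-O-benzyl-(−)-epicatechin | Brc1c(OCc9ccccc9)cc(OCc9ccccc9)c2c1O[C@H](c8ccc(OCc9ccccc9)c(OCc9ccccc9)c8)[C@H](O)C2 | intermediate
6 | 8-bromo-3,5,7,3',4'-penta-O-benzyl-(−)-epicatechin | Brc1c(OCc9ccccc9)cc(OCc9ccccc9)c2c1O[C@H](c8ccc(OCc9ccccc9)c(OCc9ccccc9)c8)[C@H](OCc9ccccc9)C2 | intermediate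
7 | 2,4,6-trihydroxybenzaldehyde | O=Cc1c(O)cc(O)cc1O | starting material
8 | 4,6-bis(benzyloxy)-2-hydroxybenzaldehyde | O=Cc1c(O)cc(OCc9ccccc9)cc1OCc9ccccc9 | intermediate
9 | 8-lithio-3,5,7,3',4'-penta-O-benzyl-epicatechin | [Li]c1c(OCc9ccccc9)cc(OCc9ccccc9)c2c1O[C@H](c8ccc(OCc9ccccc9)c(OCc9ccccc9)c8)[C@H](OCc9ccccc9)C2 | intermediate
10 | sodium 3,5-bis(benzyloxy)-2-formylphenoxide | [Na+].[O-]c1cc(OCc9ccccc9)cc(OCc9ccccc9)c1C=O | intermediate
11 | [4,6-bis(benzyloxy)-2-hydroxyphenyl](penta-O-benzyl-epicatechin-8-yl)methanol, carbinol centre undefined | OC(c1c(O)cc(OCc9ccccc9)cc1OCc9ccccc9)c1c(OCc9ccccc9)cc(OCc9ccccc9)c2c1O[C@H](c8ccc(OCc9ccccc9)c(OCc9ccccc9)c8)[C@H](OCc9ccccc9)C2 | intermediate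
12 | ethyl vinyl ether | C=COCC | starting material
13 | 3,5-bis(benzyloxy)-6-[(penta-O-benzyl-epicatechin-8-yl)methylidene]cyclohexa-2,4-dien-1-one (o-quinone methide) | O=C1C=C(OCc9ccccc9)C=C(OCc9ccccc9)C1=Cc1c(OCc9ccccc9)cc(OCc9ccccc9)c2c1O[C@H](c8ccc(OCc9ccccc9)c(OCc9ccccc9)c8)[C@H](OCc9ccccc9)C2 | intermediate
14 | 5,7-bis(benzyloxy)-2-ethoxy-4β-(penta-O-benzyl-epicatechin-8-yl)chroman, C2 undefined | CCOC1C[C@@H](c2c(OCc9ccccc9)cc(OCc9ccccc9)c3c2O[C@H](c8ccc(OCc9ccccc9)c(OCc9ccccc9)c8)[C@H](OCc9ccccc9)C3)c2c(OCc9ccccc9)cc(OCc9ccccc9)cc2O1 | intermediate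
15 | 5,7-bis(benzyloxy)-4β-(penta-O-benzyl-epicatechin-8-yl)-4H-chromene | C1=C[C@@H](c2c(OCc9ccccc9)cc(OCc9ccccc9)c3c2O[C@H](c8ccc(OCc9ccccc9)c(OCc9ccccc9)c8)[C@H](OCc9ccccc9)C3)c2c(OCc9ccccc9)cc(OCc9ccccc9)cc2O1 | intermediate
16 | 5-bromo-1,2,3-trimethoxybenzene | COc1cc(Br)cc(OC)c1OC | starting material
17 | 5-bromobenzene-1,2,3-triol | Oc1cc(Br)cc(O)c1O | intermediate
18 | 5-bromo-1,2,3-tris(benzyloxy)benzene | Brc1cc(OCc9ccccc9)c(OCc9ccccc9)c(OCc9ccccc9)c1 | intermediate
19 | bis(pinacolato)diboron | CC1(C)OB(OC1(C)C)B1OC(C)(C)C(C)(C)O1 | starting material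
20 | (SIMes)Cu alkyl at C2 (copper α) with pinacolboronate at C3 (α) of the 4β-aryl chroman | CC1(C)OB([C@@H]2[C@@H](c3c(OCc9ccccc9)cc(OCc9ccccc9)c4c3O[C@H](c8ccc(OCc9ccccc9)c(OCc9ccccc9)c8)[C@H](OCc9ccccc9)C4)c3c(OCc9ccccc9)cc(OCc9ccccc9)cc3O[C@@H]2[Cu]=C2N(c3c(C)cc(C)cc3C)CCN2c2c(C)cc(C)cc2C)OC1(C)C | intermediate
21 | benzylated U3–U4 dimer, C3 pinacolboronate on U3 (2α-aryl, 3α-boryl, 4β-aryl) | CC1(C)OB([C@@H]2[C@@H](c3c(OCc9ccccc9)cc(OCc9ccccc9)c4c3O[C@H](c8ccc(OCc9ccccc9)c(OCc9ccccc9)c8)[C@H](OCc9ccccc9)C4)c3c(OCc9ccccc9)cc(OCc9ccccc9)cc3O[C@@H]2c8cc(OCc9ccccc9)c(OCc9ccccc9)c(OCc9ccccc9)c8)OC1(C)C | intermediate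
22 | sodium perborate | [Na+].[Na+].O[B-]1(O)OO[B-](O)(O)OO1 | starting material
23 | 5,7,3',4',5'-penta-O-benzyl-epigallocatechin-(4β→8)-3,5,7,3',4'-penta-O-benzyl-epicatechin, 3-OH of U3 free | O[C@@H]1[C@@H](c2c(OCc9ccccc9)cc(OCc9ccccc9)c3c2O[C@H](c8ccc(OCc9ccccc9)c(OCc9ccccc9)c8)[C@H](OCc9ccccc9)C3)c2c(OCc9ccccc9)cc(OCc9ccccc9)cc2O[C@@H]1c8cc(OCc9ccccc9)c(OCc9ccccc9)c(OCc9ccccc9)c8 | intermediate
24 | 3,4,5-tris(benzyloxy)benzoic acid | OC(=O)c1cc(OCc9ccccc9)c(OCc9ccccc9)c(OCc9ccccc9)c1 | starting material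
25 | compound 23 esterified at O3 of U3 with 3,4,5-tris(benzyloxy)benzoic acid | O=C(O[C@@H]1[C@@H](c2c(OCc9ccccc9)cc(OCc9ccccc9)c3c2O[C@H](c8ccc(OCc9ccccc9)c(OCc9ccccc9)c8)[C@H](OCc9ccccc9)C3)c2c(OCc9ccccc9)cc(OCc9ccccc9)cc2O[C@@H]1c8cc(OCc9ccccc9)c(OCc9ccccc9)c(OCc9ccccc9)c8)c1cc(OCc9ccccc9)c(OCc9ccccc9)c(OCc9ccccc9)c1 | intermediate
26 | (−)-epigallocatechin (2R,3R) | Oc1cc(O)c2c(c1)O[C@H](c1cc(O)c(O)c(O)c1)[C@H](O)C2 | starting material
27 | 5,7,3',4',5'-penta-O-benzyl-(−)-epigallocatechin | c1c(OCc9ccccc9)cc(OCc9ccccc9)c2c1O[C@H](c8cc(OCc9ccccc9)c(OCc9ccccc9)c(OCc9ccccc9)c8)[C@H](O)C2 | intermediate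
28 | 8-bromo-5,7,3',4',5'-penta-O-benzyl-(−)-epigallocatechin | Brc1c(OCc9ccccc9)cc(OCc9ccccc9)c2c1O[C@H](c8cc(OCc9ccccc9)c(OCc9ccccc9)c(OCc9ccccc9)c8)[C@H](O)C2 | intermediate
29 | 2-ethoxyethanol | CCOCCO | starting material
30 | 8-bromo-4β-(2-ethoxyethoxy)-5,7,3',4',5'-penta-O-benzyl-epigallocatechin | CCOCCO[C@H]1c2c(OCc9ccccc9)cc(OCc9ccccc9)c(Br)c2O[C@H](c8cc(OCc9ccccc9)c(OCc9ccccc9)c(OCc9ccccc9)c8)[C@@H]1O | intermediate
31 | 8-bromo-penta-O-benzyl-epigallocatechin-(4β→8)-penta-O-benzyl-epigallocatechin | C1c2c(OCc9ccccc9)cc(OCc9ccccc9)c([C@H]3c4c(OCc9ccccc9)cc(OCc9ccccc9)c(Br)c4O[C@H](c8cc(OCc9ccccc9)c(OCc9ccccc9)c(OCc9ccccc9)c8)[C@@H]3O)c2O[C@H](c8cc(OCc9ccccc9)c(OCc9ccccc9)c(OCc9ccccc9)c8)[C@@H]1O | intermediate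
32 | dimer 31 with a 4β-(2-ethoxyethoxy) group at C4 of its lower unit (U2) | CCOCCO[C@H]1c2c(OCc9ccccc9)cc(OCc9ccccc9)c([C@H]3c4c(OCc9ccccc9)cc(OCc9ccccc9)c(Br)c4O[C@H](c8cc(OCc9ccccc9)c(OCc9ccccc9)c(OCc9ccccc9)c8)[C@@H]3O)c2O[C@H](c8cc(OCc9ccccc9)c(OCc9ccccc9)c(OCc9ccccc9)c8)[C@@H]1O | intermediate
33 | benzylated tetramer: 8-bromo derivative of the target, all phenols and O3 of U4 as benzyl ethers, 3-OH of U1 and U2 free | O=C(O[C@@H]1[C@@H](c2c(OCc9ccccc9)cc(OCc9ccccc9)c3c2O[C@H](c8ccc(OCc9ccccc9)c(OCc9ccccc9)c8)[C@H](OCc9ccccc9)C3)c2c(OCc9ccccc9)cc(OCc9ccccc9)c([C@H]3c4c(OCc9ccccc9)cc(OCc9ccccc9)c([C@H]5c6c(OCc9ccccc9)cc(OCc9ccccc9)c(Br)c6O[C@H](c8cc(OCc9ccccc9)c(OCc9ccccc9)c(OCc9ccccc9)c8)[C@@H]5O)c4O[C@H](c8cc(OCc9ccccc9)c(OCc9ccccc9)c(OCc9ccccc9)c8)[C@@H]3O)c2O[C@@H]1c8cc(OCc9ccccc9)c(OCc9ccccc9)c(OCc9ccccc9)c8)c1cc(OCc9ccccc9)c(OCc9ccccc9)c(OCc9ccccc9)c1 | intermediate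
34 | CNP0305998.1 | O=C(O[C@@H]1[C@@H](c2c(O)cc(O)c3c2O[C@H](c2ccc(O)c(O)c2)[C@H](O)C3)c2c(O)cc(O)c([C@H]3c4c(O)cc(O)c([C@H]5c6c(O)cc(O)cc6O[C@H](c6cc(O)c(O)c(O)c6)[C@@H]5O)c4O[C@H](c4cc(O)c(O)c(O)c4)[C@@H]3O)c2O[C@@H]1c1cc(O)c(O)c(O)c1)c1cc(O)c(O)c(O)c1 | target

Total step count: 19 steps.
Longest linear sequence: 11 steps (steps 1, 2, 3, 5, 6, 7, 10, 11, 12, 18, 19).

Steps most likely to fail

Step 10. Borylcupration of the electron-rich, crowded enol ether may be too slow, so that the arylpalladium species is diverted into direct borylation of 18 or Heck-type arylation. The regiochemistry may also invert (copper at C3, then β-aryloxide elimination and ring opening), or the facial selectivity may be incomplete. The fallback uses known chemistry and sets out from chromene 15. Epoxidation with dimethyldioxirane (acetone/CH2Cl2, −78 °C) on the face away from the C4 aryl group should give the 2α,3α-epoxy-4β-aryl chroman F1. Bromide 18 is converted with n-BuLi into 3,4,5-tris(benzyloxy)phenyllithium F2 and then with AlCl3 (one third equivalent) into tris[3,4,5-tris(benzyloxy)phenyl]aluminium F3. The alane opens the acetal epoxide at C2 and delivers its aryl group on the face of the aluminium-bound C3 oxygen, the syn C-arylation known for glycal epoxides. This gives the 2,3-cis alcohol directly, and the route is rejoined at compound 23.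

Step 6. Facial selectivity at C4 may be poor, either because the catalyst and the remote U4 stereocentres are mismatched or because an unbound diaryl cation reacts in a background pathway; acid-induced oligomerisation of the vinyl ether is a second risk. The fallback is auxiliary-controlled and sets out from aldehyde 8 and aryllithium 9 (from bromide 6 as in step 5). Aldehyde 8 is converted with Boc2O/DMAP into 3,5-bis(benzyloxy)-2-formylphenyl tert-butyl carbonate F4. Aryllithium 9 is added to F4 at −78 °C, followed by MgBr2·OEt2 and (1S,2R)-2-phenylcyclohexyl vinyl ether F5, which is made from (1S,2R)-2-phenylcyclohexanol and ethyl vinyl ether with Hg(OAc)2; its enantiomer is used if the sense requires. Carbonate transfer to the benzylic alkoxide and its expulsion generate the same o-quinone methide 13 at low temperature. Endo cycloaddition on the open face of the chiral vinyl ether should give the 2,4-cis 2-[(1S,2R)-2-phenylcyclohexyloxy]-4β-aryl chroman F6. Elimination with TMSOTf/i-Pr2NEt as in step 7 rejoins the route at compound 15.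

Step 18. Capture of the C4 cation by the hindered, ester-bearing dimer may be slow, so that the activated donor is lost by elimination, acid scrambles the interflavan bonds, or attack strays to a C6 position. The fallback sets out from 32, which is treated with phenylmethanethiol and BF3·OEt2 (CH2Cl2, −78 °C) to give the 4β-benzylsulfanyl U1–U2 dimer F7. This thioether is stable to acid and is then activated with thiophilic AgBF4 (THF, 0 °C) in the presence of 25, the silver-promoted coupling known for 4-benzylsulfanyl flavan-3-ols. The same 4β C4–C8 bond is formed under nearly neutral conditions, and the route is rejoined at compound 33.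

Further compounds
F1 | step 10 | 5,7-bis(benzyloxy)-2α,3α-epoxy-4β-(penta-O-benzyl-epicatechin-8-yl)chroman | O1[C@@H]2[C@@H](c3c(OCc9ccccc9)cc(OCc9ccccc9)c4c3O[C@H](c8ccc(OCc9ccccc9)c(OCc9ccccc9)c8)[C@H](OCc9ccccc9)C4)c3c(OCc9ccccc9)cc(OCc9ccccc9)cc3O[C@@H]21
F2 | step 10 | 3,4,5-tris(benzyloxy)phenyllithium | [Li]c1cc(OCc9ccccc9)c(OCc9ccccc9)c(OCc9ccccc9)c1
F3 | step 10 | tris[3,4,5-tris(benzyloxy)phenyl]aluminium | [Al](c1cc(OCc9ccccc9)c(OCc9ccccc9)c(OCc9ccccc9)c1)(c1cc(OCc9ccccc9)c(OCc9ccccc9)c(OCc9ccccc9)c1)c1cc(OCc9ccccc9)c(OCc9ccccc9)c(OCc9ccccc9)c1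
F4 | step 6 | 3,5-bis(benzyloxy)-2-formylphenyl tert-butyl carbonate | CC(C)(C)OC(=O)Oc1cc(OCc9ccccc9)cc(OCc9ccccc9)c1C=O
F5 | step 6 | (1S,2R)-2-phenylcyclohexyl vinyl ether | C=CO[C@H]1CCCC[C@@H]1c1ccccc1
F6 | step 6 | 5,7-bis(benzyloxy)-2β-[(1S,2R)-2-phenylcyclohexyloxy]-4β-(penta-O-benzyl-epicatechin-8-yl)chroman (2,4-cis) | O([C@H]1CCCC[C@@H]1c1ccccc1)[C@H]1C[C@@H](c2c(OCc9ccccc9)cc(OCc9ccccc9)c3c2O[C@H](c8ccc(OCc9ccccc9)c(OCc9ccccc9)c8)[C@H](OCc9ccccc9)C3)c2c(OCc9ccccc9)cc(OCc9ccccc9)cc2O1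
F7 | step 18 | dimer 31 with a 4β-benzylsulfanyl group at C4 of its lower unit (U2) | c9ccccc9CS[C@H]1c2c(OCc9ccccc9)cc(OCc9ccccc9)c([C@H]3c4c(OCc9ccccc9)cc(OCc9ccccc9)c(Br)c4O[C@H](c8cc(OCc9ccccc9)c(OCc9ccccc9)c(OCc9ccccc9)c8)[C@@H]3O)c2O[C@H](c8cc(OCc9ccccc9)c(OCc9ccccc9)c(OCc9ccccc9)c8)[C@@H]1O
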